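**The ratio.** Between the north and south runs one ratio stands still. I call it the nucleophile return, ρ: target in M at the last reading, over nucleophile charged in M. North gives 0.386 and south 0.377, and I carry their mean, ρ = 0.382.

| setting | north | south | delta | epsilon |
|---|---|---|---|---|
| electrophile | 0.30 M | 0.30 M | 0.30 M | 0.30 M |
| nucleophile | 0.17 M | 0.35 M | 0.270 M | 0.540 M |
| free base | 0.60 M | 0.60 M | 0.600 M | 0.600 M |
| remark | run made earlier | run made earlier |  |  |
| time |  |  | 8.0 h | 8.0 h |

| run | time / h | electrophile / % | side product / % | target / % |
|---|---|---|---|---|
| north | 0.833 | 71.0 | 0.8 | 10.5 |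
| north | 1.50 | 58.0 | 3.1 | 15.4 |
| north | 2.50 | 44.1 | 4.6 | 18.1 |
| north | 3.00 | 39.0 | 3.6 | 19.4 |
| north | 4.00 | 34.5 | 7.3 | 20.5 |
| north | 5.00 | 28.2 | 7.2 | 20.1 |
| north | 6.00 | 26.6 | 9.9 | 21.9 |
| south | 0.833 | 61.4 | 3.1 | 21.1 |
| south | 1.50 | 46.3 | 2.8 | 30.2 |
| south | 2.50 | 32.7 | 5.7 | 36.6 |
| south | 3.00 | 30.6 | 6.7 | 37.9 |
| south | 4.00 | 22.8 | 8.6 | 37.3 |
| south | 5.00 | 17.3 | 11.5 | 38.4 |
| south | 6.00 | 14.4 | 12.6 | 44.0 |

(each reading ± 1 percentage point)

- percentages count the electrophile that a species holds: one side product counts as two

* which of these there is most of at the end, counted by the electrophile in it, delta (target / electrophile / side product)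
* which of these there is most of at the end, counted by the electrophile in it, epsilon (target / electrophile / side product)
* the largest of these amounts at the end, in percent of the electrophile charged, delta
* the largest of these amounts at the end, in percent of the electrophile charged, epsilon

**In the flasks.** You take over delta and epsilon, which differ in nucleophile. Delta charges less of it than of electrophile. Expect unseen material: north's three read species add up to 58.4% at its last reading.

**When you come.** My reckoning is target = ρ × nucleophile / electrophile, which gives 34.4% in delta. In epsilon it gives 68.7%, but that charge lies beyond south's, so I trust this figure less.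

**Do not touch.** Leave the nucleophile charge alone. From north to south it rose twice, and the last target reading rose twice, while waiting took north's target from 20.5% to 21.9% between 4.00 h and 6.00 h.

**The forecast.** It names target in delta at 34% (29% to 39%) and target in epsilon at 58% (49% to 67%). That epsilon figure stands lower than mine, reached as “about 58%, with some saturation”.

**The result.**

    electrophile + nucleophile → acid set free + target (k = 0.0210 M⁻¹ min⁻¹)
    nucleophile + acid set free ⇌ idle adduct, settled at all times (K = 1200 M⁻¹)
    electrophile + target → side product (k = 0.00560 M⁻¹ min⁻¹)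
    acid set free + free base ⇌ salt of the base, settled at all times (K = 2.90 M⁻¹)
    nucleophile + acid set free ⇌ protonated nucleophile, settled at all times (K = 150 M⁻¹)
    2 electrophile → homo dimer (k = 0.00850 M⁻¹ min⁻¹)

Delta ends at 33.3% target and epsilon at 59.7% target, as the forecast said. At 8.00 h delta holds 0.101 M idle adduct beside 0.0999 M target. The return comes out at 0.370 in delta and 0.332 in epsilon. For delta's neighbour with 0.11 M nucleophile, ρ reckons 14.0% target, and that flask holds 14.0%.

(The data were computed from invented constants, noise included.)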